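## Retrosynthetic overview
1. Manuifolin D comes from its 7,2′-bis-TIPS ether by one global desilylation.
2. The pyran is the only ring that is built, and it is closed last. One anodic operation on an acyclic (2R)-1-aryl-3-aryloxypropan-2-ol forms C3–C1′ (1,2-aryl shift with inversion) and C4–C4a (Friedel–Crafts closure).
3. That alcohol comes from a B-ring aryllithium and an A-ring (R)-glycidyl ether. The single stereocentre is bought in (R)-glycidyl nosylate.
4. The B ring comes from 4-bromoresorcinol by O-prenylation, silylation, aromatic Claisen rearrangement (prenyl to 1,1-dimethylallyl) and a second O-prenylation. The A ring comes from resorcinol.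

Assumption: the SMILES descriptor corresponds to (3R), and the (R)-glycidyl nosylate is bought at ≥99 % ee.

## Route

Step 1
Reactants: 1 4-bromoresorcinol
Product: 2 2-bromo-5-(3-methylbut-2-enyloxy)phenol
Conditions: prenyl bromide (1.0 equiv), K2CO3 (1.1 equiv), acetone, 25→40 °C, 16 h
Reagents that add atoms: prenyl bromide CC(C)=CCBr
Why: Williamson ether synthesis in which the unhindered OH para to Br is alkylated faster than the OH next to bromine, whose phenoxide is less basic and shielded, and the minor isomer and bis-ether are removed by chromatography.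

Step 2
Reactants: 2 2-bromo-5-(3-methylbut-2-enyloxy)phenol
Product: 3 [2-bromo-5-(3-methylbut-2-enyloxy)phenoxy]triisopropylsilane
Conditions: TIPSCl, imidazole, DMF, 25 °C
Reagents that add atoms: triisopropylsilyl chloride CC(C)[Si](Cl)(C(C)C)C(C)C
Why: Standard imidazole-promoted O-silylation, and the bulky TIPS group later shields C3′ in step 3 and makes the 2′-oxygen a poor neighbouring group in step 8.

Step 3
Reactants: 3 [2-bromo-5-(3-methylbut-2-enyloxy)phenoxy]triisopropylsilane
Product: 5 4-bromo-2-(2-methylbut-3-en-2-yl)-5-(triisopropylsilyloxy)phenol, via ortho-dienone 4 (not isolated)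
Conditions: PhNEt2, 190 °C, sealed tube, Ar, 3 h
Reagents that add atoms: none
Why: Aromatic Claisen rearrangement, in which the [3,3] shift delivers the prenyl unit inverted as 1,1-dimethylallyl to the free ortho carbon remote from OTIPS, dienone 4 tautomerises to the phenol, and the basic solvent suppresses cyclisation to a dihydrobenzofuran.

Step 4
Reactants: 5 4-bromo-2-(2-methylbut-3-en-2-yl)-5-(triisopropylsilyloxy)phenol
Product: 6 [2-bromo-4-(2-methylbut-3-en-2-yl)-5-(3-methylbut-2-enyloxy)phenoxy]triisopropylsilane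
Conditions: prenyl bromide (1.3 equiv), K2CO3, acetone, reflux
Reagents that add atoms: prenyl bromide CC(C)=CCBr
Why: Williamson ether synthesis on the only free phenol, with the aryl TIPS ether and aryl bromide inert to K2CO3 in acetone.

Step 5
Reactants: 7 resorcinol
Product: 8 3-(triisopropylsilyloxy)phenol
Conditions: 7 (3 equiv), TIPSCl (1 equiv), imidazole, DMF, 0→25 °C, aqueous wash
Reagents that add atoms: triisopropylsilyl chloride CC(C)[Si](Cl)(C(C)C)C(C)C
Why: Statistical monosilylation made efficient by an excess of cheap, water-soluble resorcinol that is washed out.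

Step 6
Reactants: 8 3-(triisopropylsilyloxy)phenol; 9 (R)-glycidyl 3-nitrobenzenesulfonate
Product: 10 (2R)-2-{[3-(triisopropylsilyloxy)phenoxy]methyl}oxirane
Conditions: K2CO3, acetone, 50 °C
Reagents that add atoms: none
Why: SN2 O-alkylation at the primary C–ONs carbon, which is a far better electrophile than the epoxide, so the bought stereocentre is not touched and stays (R).

Step 7
Reactants: 6 [2-bromo-4-(2-methylbut-3-en-2-yl)-5-(3-methylbut-2-enyloxy)phenoxy]triisopropylsilane; 10 (2R)-2-{[3-(triisopropylsilyloxy)phenoxy]methyl}oxirane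
Product: 12 (2R)-1-[5-(2-methylbut-3-en-2-yl)-4-(3-methylbut-2-enyloxy)-2-(triisopropylsilyloxy)phenyl]-3-[3-(triisopropylsilyloxy)phenoxy]propan-2-ol, via aryllithium 11 (not isolated)
Conditions: n-BuLi (1.05 equiv), THF, −78 °C, 15 min; then 10 (1.2 equiv), BF3·OEt2 (1.2 equiv), −78 °C, 1 h; H2O
Reagents that add atoms: none
Why: Bromine–lithium exchange followed by BF3-promoted SN2 opening of the epoxide at its terminal CH2 leaves the C–O stereocentre unchanged, and at −78 °C the TIPS group is too slow for O→C (retro-Brook) migration.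

Step 8
Reactants: 12 (2R)-1-[5-(2-methylbut-3-en-2-yl)-4-(3-methylbut-2-enyloxy)-2-(triisopropylsilyloxy)phenyl]-3-[3-(triisopropylsilyloxy)phenoxy]propan-2-ol
Product: 15 (3R)-3-[5-(2-methylbut-3-en-2-yl)-4-(3-methylbut-2-enyloxy)-2-(triisopropylsilyloxy)phenyl]-7-(triisopropylsilyloxy)chroman, via alkoxyphosphonium ion 13 (not isolated), via phenonium ion 14 (not isolated)
Conditions: PPh3 (1.2 equiv), 2,6-lutidinium triflate (0.1 M), CH2Cl2–HFIP 4:1, undivided cell, graphite(+)/Pt(−), 5 mA cm⁻², anode ≤ +1.1 V vs SCE, 2.4 F mol⁻¹ (until PPh3 is consumed), 0 °C; then 25 °C, 2 h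
Reagents that add atoms: none
Why: Proposed new method: anodic phosphine-mediated dehydroxylative 1,2-aryl shift/Friedel–Crafts annulation, in which PPh3 (Ep about +1.0 V vs SCE) is oxidised below the oxygenated arenes (about +1.3 V or higher) and the alkenes (above +1.8 V), its radical cation is trapped by the secondary OH and oxidised again to alkoxyphosphonium 13 with the C–O configuration kept, the 2,4-dioxygenated B ring expels Ph3P=O from the rear (Ar1-3 participation, clean inversion at the bought stereocentre) to give phenonium 14, and the tethered A ring opens 14 at its unsubstituted CH2, para to OTIPS, in the same 6-endo geometry that turns aryl glycidyl ethers into chroman-3-ols, so C3–C1′ and C4–C4a form in one operation and (2R)-12 becomes (3R)-15 while cathodic H2 evolution removes both protons and keeps the medium near neutral for the prenyl ether; the closest known reaction types are the anodic preparation of alkoxytriphenylphosphonium salts from alcohols with SN2 capture (an electrochemical Appel/Mitsunobu-type activation) and the acid/HFIP-promoted stereospecific Friedel–Crafts reaction of β-aryl alcohols through phenonium ions, which have not been merged or used to close a chroman.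

Step 9
Reactants: 15 (3R)-3-[5-(2-methylbut-3-en-2-yl)-4-(3-methylbut-2-enyloxy)-2-(triisopropylsilyloxy)phenyl]-7-(triisopropylsilyloxy)chroman
Product: 16 Manuifolin D
Conditions: TBAF (2.2 equiv), AcOH (2.2 equiv), THF, 0 °C, 30 min
Reagents that add atoms: none
Why: Buffered fluoride desilylation frees both phenols without affecting the prenyl ether, the alkenes or the non-acidic C3 stereocentre.

## Compound list
1 | 4-bromoresorcinol | Oc1ccc(Br)c(O)c1 | starting material
2 | 2-bromo-5-(3-methylbut-2-enyloxy)phenol | CC(C)=CCOc1ccc(Br)c(O)c1 | intermediate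
3 | [2-bromo-5-(3-methylbut-2-enyloxy)phenoxy]triisopropylsilane | CC(C)=CCOc1ccc(Br)c(O[Si](C(C)C)(C(C)C)C(C)C)c1 | intermediate
4 | 4-bromo-6-(2-methylbut-3-en-2-yl)-3-(triisopropylsilyloxy)cyclohexa-2,4-dien-1-one (racemic, transient) | O=C1C=C(O[Si](C(C)C)(C(C)C)C(C)C)C(Br)=CC1C(C)(C)C=C | intermediate
5 | 4-bromo-2-(2-methylbut-3-en-2-yl)-5-(triisopropylsilyloxy)phenol | C=CC(C)(C)c1cc(Br)c(O[Si](C(C)C)(C(C)C)C(C)C)cc1O | intermediate
6 | [2-bromo-4-(2-methylbut-3-en-2-yl)-5-(3-methylbut-2-enyloxy)phenoxy]triisopropylsilane | C=CC(C)(C)c1cc(Br)c(O[Si](C(C)C)(C(C)C)C(C)C)cc1OCC=C(C)C | intermediate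
7 | resorcinol | Oc1cccc(O)c1 | starting material
8 | 3-(triisopropylsilyloxy)phenol | CC(C)[Si](Oc1cccc(O)c1)(C(C)C)C(C)C | intermediate
9 | (R)-glycidyl 3-nitrobenzenesulfonate | O=S(=O)(OC[C@H]1CO1)c1cccc([N+](=O)[O-])c1 | starting material
10 | (2R)-2-{[3-(triisopropylsilyloxy)phenoxy]methyl}oxirane | CC(C)[Si](Oc1cccc(OC[C@H]2CO2)c1)(C(C)C)C(C)C | intermediate
11 | [5-(2-methylbut-3-en-2-yl)-4-(3-methylbut-2-enyloxy)-2-(triisopropylsilyloxy)phenyl]lithium | [Li]c1cc(C(C)(C)C=C)c(OCC=C(C)C)cc1O[Si](C(C)C)(C(C)C)C(C)C | intermediate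
12 | (2R)-1-[5-(2-methylbut-3-en-2-yl)-4-(3-methylbut-2-enyloxy)-2-(triisopropylsilyloxy)phenyl]-3-[3-(triisopropylsilyloxy)phenoxy]propan-2-ol | CC(C)[Si](Oc1cccc(OC[C@H](O)Cc2cc(C(C)(C)C=C)c(OCC=C(C)C)cc2O[Si](C(C)C)(C(C)C)C(C)C)c1)(C(C)C)C(C)C | intermediate
13 | (2R)-alkoxytriphenylphosphonium cation of 12 (O–PPh3⁺ in place of OH) | CC(C)[Si](Oc1cccc(OC[C@H](O[P+](c2ccccc2)(c2ccccc2)c2ccccc2)Cc2cc(C(C)(C)C=C)c(OCC=C(C)C)cc2O[Si](C(C)C)(C(C)C)C(C)C)c1)(C(C)C)C(C)C | intermediate
14 | phenonium ion: spiro[2.5]octadienyl cation, drawn as its 4′-oxocarbenium form, with (R)-CH(CH2OAr) in the cyclopropane and the spiro centre unspecified | C=CC(C)(C)C1=CC2(C[C@H]2COc3cccc(O[Si](C(C)C)(C(C)C)C(C)C)c3)C(O[Si](C(C)C)(C(C)C)C(C)C)=CC1=[O+]CC=C(C)C | intermediate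
15 | (3R)-3-[5-(2-methylbut-3-en-2-yl)-4-(3-methylbut-2-enyloxy)-2-(triisopropylsilyloxy)phenyl]-7-(triisopropylsilyloxy)chroman | C=CC(C)(C)c1cc([C@@H]2COc3cc(O[Si](C(C)C)(C(C)C)C(C)C)ccc3C2)c(O[Si](C(C)C)(C(C)C)C(C)C)cc1OCC=C(C)C | intermediate
16 | Manuifolin D, (3R)-3-[2-hydroxy-5-(2-methylbut-3-en-2-yl)-4-(3-methylbut-2-enyloxy)phenyl]chroman-7-ol | C=CC(C)(C)c1cc([C@@H]2COc3cc(O)ccc3C2)c(O)cc1OCC=C(C)C | target

## Step count and risks
Total steps: 9. Longest linear sequence: 7 (steps 1, 2, 3, 4, 7, 8, 9).

**Step 8 (the proposed new step).**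
- Possible failures:
  - Competing anodic oxidation of the B ring.
  - Capture of the phenonium ion by residual PPh3.
  - Participation of the 2′-oxygen, which would give a dihydrobenzofuran.
  - A hydride shift to the benzylic cation, which would give a 4-arylchroman.
  - Loss of prenyl cation from the phenonium ion.
- The fallback uses known chemistry and no electrolysis, and it sets out from 12.
- MsCl and Et3N in CH2Cl2 at −20 °C give (2R)-1-[5-(2-methylbut-3-en-2-yl)-4-(3-methylbut-2-enyloxy)-2-(triisopropylsilyloxy)phenyl]-3-[3-(triisopropylsilyloxy)phenoxy]propan-2-yl methanesulfonate F1.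
- F1 is used crude and solvolysed in HFIP buffered with 2,6-lutidine at 25–40 °C. This is the classical aryl-assisted sulfonate solvolysis with intramolecular Friedel–Crafts capture, and it inverts at the carbinol carbon.
- It comes back to the route at 15.

**Step 3.**
- Possible failures are thermal loss of isoprene, partial migration to C3′, and cyclisation of the product phenol.
- The fallback replaces the sigmatropic step by a cross-coupling and sets out from 1.
- NBS (1 equiv) in MeCN gives 4,6-dibromoresorcinol F2, in which both OH groups are equivalent.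
- Mono-alkylation with prenyl bromide and K2CO3 gives 2,4-dibromo-5-(3-methylbut-2-enyloxy)phenol F3.
- TIPSCl and imidazole give [2,4-dibromo-5-(3-methylbut-2-enyloxy)phenoxy]triisopropylsilane F4.
- A ligand-controlled γ-selective Suzuki–Miyaura allylation then installs the 1,1-dimethylallyl group. It uses prenylboronic acid pinacol ester, Pd(OAc)2 with a γ-selective biarylphosphine, aqueous K3PO4 and THF at 40 °C.
- The coupling should occur at the C–Br next to the prenyl ether, which is less hindered than the C–Br next to OTIPS.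
- It comes back to the route at 6.

**Step 7.**
- Possible failures are O→C silyl migration in aryllithium 11, BF3-induced self-cyclisation of 10, and Wittig-type chemistry of the prenyl ether.
- The fallback avoids any polar aryl–metal species and sets out from 6 and 10.
- It is a nickel-catalysed reductive cross-electrophile coupling with NiCl2(dme)/2,2′-bipyridine 10 mol %, NaI, Et3N·HCl and Zn in DMPU at 25 °C.
- The epoxide is first opened at its terminus to (2S)-1-iodo-3-[3-(triisopropylsilyloxy)phenoxy]propan-2-ol F5. The primary C–I bond of F5 then couples with the aryl bromide.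
- The carbinol stereocentre is never involved.
- It comes back to the route at 12.

## Further compounds
F1 | step 8 | (2R)-1-[5-(2-methylbut-3-en-2-yl)-4-(3-methylbut-2-enyloxy)-2-(triisopropylsilyloxy)phenyl]-3-[3-(triisopropylsilyloxy)phenoxy]propan-2-yl methanesulfonate | CC(C)[Si](Oc1cccc(OC[C@H](OS(C)(=O)=O)Cc2cc(C(C)(C)C=C)c(OCC=C(C)C)cc2O[Si](C(C)C)(C(C)C)C(C)C)c1)(C(C)C)C(C)C
F2 | step 3 | 4,6-dibromoresorcinol | Oc1cc(O)c(Br)cc1Br
F3 | step 3 | 2,4-dibromo-5-(3-methylbut-2-enyloxy)phenol | CC(C)=CCOc1cc(O)c(Br)cc1Br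
F4 | step 3 | [2,4-dibromo-5-(3-methylbut-2-enyloxy)phenoxy]triisopropylsilane | CC(C)=CCOc1cc(O[Si](C(C)C)(C(C)C)C(C)C)c(Br)cc1Br
F5 | step 7 | (2S)-1-iodo-3-[3-(triisopropylsilyloxy)phenoxy]propan-2-ol | CC(C)[Si](Oc1cccc(OC[C@H](O)CI)c1)(C(C)C)C(C)C
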